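**Strategy.** The oxane is disconnected at O1–C6, between the ring oxygen and the carbon bearing the 2-(4-hydroxyphenyl)ethyl chain. The key step exploits ring A on C4: its three oxygens stabilise an allyl cation spanning C4–C5–C6, so mild acid ionises an acyclic hept-4-ene-1,3-diol (tertiary ring-A carbinol, both epimers; benzylic carbinol 1S) and the benzylic hydroxyl, the future O1 on C2, closes onto C6. One operation forms the ring, erases the epimer mixture stereoconvergently and sets C6 cis to C2. Hydrogenation anti to both substituents then sets C4 and frees two phenols; lithiation/acetylation, Claisen–Schmidt condensation and acetal cleavage complete the chalcone.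

Key step: step 7

Remark: the bisphosphoramide antipode used in step 4 is the one that directs attack to the Si face of the aldehyde (1S carbinol); all compounds marked as starting materials are taken as commercial.

**Step 1**
Reactants: 1 1-(benzyloxy)-4-iodobenzene; 2 prop-2-en-1-ol
Product: 3 3-[4-(benzyloxy)phenyl]propanal
Conditions: Pd(OAc)2 (3 mol%), n-Bu4NCl, NaHCO3, DMF, 45 °C
Reagents that add atoms: none
Why: Heck reaction of an aryl iodide with an allylic alcohol, in which β-hydride elimination toward the carbinol carbon gives the enol and hence the saturated 3-aryl aldehyde.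

**Step 2**
Reactants: 3 3-[4-(benzyloxy)phenyl]propanal; 4 1-(triphenyl-λ5-phosphanylidene)propan-2-one
Product: 5 (3E)-6-[4-(benzyloxy)phenyl]hex-3-en-2-one
Conditions: CH2Cl2, 40 °C
Reagents that add atoms: none
Why: Wittig olefination with a stabilised ylide should give the E-enone.

**Step 3**
Reactants: 5 (3E)-6-[4-(benzyloxy)phenyl]hex-3-en-2-one
Product: 6 {[(3E)-6-[4-(benzyloxy)phenyl]hexa-1,3-dien-2-yl]oxy}trimethylsilane
Conditions: TMSCl, LDA, THF, −78 °C (in situ quench); non-aqueous work-up, used crude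
Reagents that add atoms: chlorotrimethylsilane, C[Si](C)(C)Cl
Why: Kinetic deprotonation at the methyl group with immediate O-silylation (silyl enol ether formation) should give the cross-conjugated 2-silyloxydiene and not the γ-deprotonated isomer.

**Step 4**
Reactants: 6 {[(3E)-6-[4-(benzyloxy)phenyl]hexa-1,3-dien-2-yl]oxy}trimethylsilane; 7 4-(benzyloxy)benzaldehyde
Product: 8 (1S,4E)-1,7-bis[4-(benzyloxy)phenyl]-1-hydroxyhept-4-en-3-one
Conditions: SiCl4, chiral 1,1'-binaphthyl-2,2'-diamine-derived bisphosphoramide (5 mol%), i-Pr2NEt (cat.), CH2Cl2, −78 °C; then aq NaHCO3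
Reagents that add atoms: none
Why: Mukaiyama aldol addition under Lewis-base-activated SiCl4 catalysis, a system suited to methyl-ketone enol silanes and aromatic aldehydes, in which the phosphoramide-bound silicon cation shields one aldehyde face so that Si-face attack sets C1 as S.

**Step 5**
Reactants: 9 5-methoxybenzene-1,3-diol
Product: 10 1-methoxy-3,5-bis(methoxymethoxy)benzene
Conditions: NaH, MOMCl, DMF, 0 °C to rt
Reagents that add atoms: chloromethyl methyl ether, COCCl
Why: Williamson-type O-alkylation of both phenoxides installs the two MOM ethers that later direct lithiation.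

**Step 6**
Reactants: 8 (1S,4E)-1,7-bis[4-(benzyloxy)phenyl]-1-hydroxyhept-4-en-3-one; 10 1-methoxy-3,5-bis(methoxymethoxy)benzene
Product: 13 (1S,4E)-1,7-bis[4-(benzyloxy)phenyl]-3-[4-methoxy-2,6-bis(methoxymethoxy)phenyl]hept-4-ene-1,3-diol (both C3 epimers), via aryllithium 11 (not isolated), via arylcerium dichloride 12 (not isolated)
Conditions: 10 (2.5 equiv), n-BuLi, TMEDA, THF, 0 °C; CeCl3, −78 °C; then 8, −78 °C; aq NaHCO3, used without chromatography
Reagents that add atoms: none
Why: Directed ortho-metalation between the two MOM ethers gives 11, transmetalation gives the weakly basic organocerium 12, and its 1,2-addition to the enone carbonyl (one equivalent is spent on the hydroxyl) should give the tertiary carbinol as both C3 epimers, a mixture that is harmless because step 7 destroys this centre.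

**Step 7**
Reactants: 13 (1S,4E)-1,7-bis[4-(benzyloxy)phenyl]-3-[4-methoxy-2,6-bis(methoxymethoxy)phenyl]hept-4-ene-1,3-diol
Product: 14 (2S,6S)-2-[4-(benzyloxy)phenyl]-6-{2-[4-(benzyloxy)phenyl]ethyl}-4-[4-methoxy-2,6-bis(methoxymethoxy)phenyl]-3,6-dihydro-2H-pyran
Conditions: PPTS (10 mol%), 4 Å molecular sieves, CH2Cl2, 0 °C to rt
Reagents that add atoms: none
Why: Protonation and loss of water from the tertiary carbinol should give an allyl cation over C3–C4–C5 of the heptene (C4–C5–C6 of the future ring) that is conjugated with the 2,4,6-trioxygenated ring A, and the C1 hydroxyl then adds to the distal terminus to form the O1–C6 bond. The closest known reaction type is the acid- or metal-catalysed dehydrative cyclisation of hydroxy allylic alcohols with allylic transposition, which gives 2,6-cis-dihydropyrans. The ring closes in the 6-endo-trig mode, the double bond ending inside the ring at C4=C5. The only new stereocentre, C6, is controlled by the existing 1S centre: in the half-chair transition state the C2 aryl group sits pseudo-equatorial and the E-configured allyl terminus places the arylethyl chain pseudo-equatorial, and because the allylic ether can re-ionise, any 2,6-trans isomer should drain into the more stable cis isomer (2S,6S). Both C3 epimers of 13 converge on the same cation, so the step is stereoconvergent. The selectivity needed is ionisation at the tertiary carbinol and not at the secondary benzylic C1–OH, which the far greater stabilisation by ring A and the weak acid secure; the MOM and benzyl ether oxygens are poor nucleophiles, so closure by the free hydroxyl should outrun chromene formation or proton loss to a diene.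

**Step 8**
Reactants: 14 (2S,6S)-2-[4-(benzyloxy)phenyl]-6-{2-[4-(benzyloxy)phenyl]ethyl}-4-[4-methoxy-2,6-bis(methoxymethoxy)phenyl]-3,6-dihydro-2H-pyran
Product: 15 4-[(2S,4R,6S)-6-[2-(4-hydroxyphenyl)ethyl]-4-[4-methoxy-2,6-bis(methoxymethoxy)phenyl]oxan-2-yl]phenol
Conditions: H2 (1 atm), 10% Pd/C, EtOAc, rt
Reagents that add atoms: none
Why: Heterogeneous catalytic hydrogenation with concurrent hydrogenolysis of both benzyl ethers, in which the alkene should adsorb on the face that carries only the axial hydrogens of C2 and C6, so that hydrogen reaches C4 anti to both pseudo-equatorial substituents and sets C4 as R with ring A equatorial (all-cis, also the most stable isomer).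

**Step 9**
Reactants: 15 4-[(2S,4R,6S)-6-[2-(4-hydroxyphenyl)ethyl]-4-[4-methoxy-2,6-bis(methoxymethoxy)phenyl]oxan-2-yl]phenol; 16 N-methoxy-N-methylacetamide
Product: 18 1-{3-[(2S,4R,6S)-2-(4-hydroxyphenyl)-6-[2-(4-hydroxyphenyl)ethyl]oxan-4-yl]-6-methoxy-2,4-bis(methoxymethoxy)phenyl}ethan-1-one, via trilithiated intermediate 17 (not isolated)
Conditions: n-BuLi (3.3 equiv), THF, −78 to 0 °C; then 16, −78 °C to rt; aq NH4Cl
Reagents that add atoms: none
Why: Directed ortho-metalation followed by Weinreb ketone synthesis, in which the two phenols are masked in situ as lithium phenoxides (which shuts down lithiation of their rings), the third equivalent removes the ring-A hydrogen flanked by OMOM and OMe (the two such positions are equivalent by rotation about the C4–aryl bond) and the chelated tetrahedral adduct stops at the methyl ketone.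

**Step 10**
Reactants: 18 1-{3-[(2S,4R,6S)-2-(4-hydroxyphenyl)-6-[2-(4-hydroxyphenyl)ethyl]oxan-4-yl]-6-methoxy-2,4-bis(methoxymethoxy)phenyl}ethan-1-one; 19 4-(methoxymethoxy)benzaldehyde
Product: 20 (2E)-1-{3-[(2S,4R,6S)-2-(4-hydroxyphenyl)-6-[2-(4-hydroxyphenyl)ethyl]oxan-4-yl]-6-methoxy-2,4-bis(methoxymethoxy)phenyl}-3-[4-(methoxymethoxy)phenyl]prop-2-en-1-one
Conditions: KOH (excess), EtOH/H2O, rt to 50 °C
Reagents that add atoms: none
Why: Claisen–Schmidt condensation of the methyl ketone enolate with a non-enolisable aldehyde, where E1cB dehydration should give the E-enone while the two spectator phenols ride through as phenoxides.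

**Step 11**
Reactants: 20 (2E)-1-{3-[(2S,4R,6S)-2-(4-hydroxyphenyl)-6-[2-(4-hydroxyphenyl)ethyl]oxan-4-yl]-6-methoxy-2,4-bis(methoxymethoxy)phenyl}-3-[4-(methoxymethoxy)phenyl]prop-2-en-1-one
Product: 21 (2E)-1-{2,4-dihydroxy-3-[(2S,4R,6S)-2-(4-hydroxyphenyl)-6-[2-(4-hydroxyphenyl)ethyl]oxan-4-yl]-6-methoxyphenyl}-3-(4-hydroxyphenyl)prop-2-en-1-one
Conditions: 3 M aq HCl, MeOH, rt
Reagents that add atoms: none
Why: Acid-catalysed cleavage of the three MOM acetals by transacetalisation to methanol, under which the all-equatorial oxane, being the thermodynamic isomer, should not lose its configuration even if the benzylic C2–O bond ionises reversibly.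

**Compound list**
1 | 1-(benzyloxy)-4-iodobenzene | Ic1ccc(OCc2ccccc2)cc1 | starting material
2 | prop-2-en-1-ol | C=CCO | starting material
3 | 3-[4-(benzyloxy)phenyl]propanal | O=CCCc1ccc(OCc2ccccc2)cc1 | intermediate
4 | 1-(triphenyl-λ5-phosphanylidene)propan-2-one | CC(=O)C=P(c1ccccc1)(c1ccccc1)c1ccccc1 | starting material
5 | (3E)-6-[4-(benzyloxy)phenyl]hex-3-en-2-one | CC(=O)/C=C/CCc1ccc(OCc2ccccc2)cc1 | intermediate
6 | {[(3E)-6-[4-(benzyloxy)phenyl]hexa-1,3-dien-2-yl]oxy}trimethylsilane | C=C(O[Si](C)(C)C)/C=C/CCc1ccc(OCc2ccccc2)cc1 | intermediate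
7 | 4-(benzyloxy)benzaldehyde | O=Cc1ccc(OCc2ccccc2)cc1 | starting material
8 | (1S,4E)-1,7-bis[4-(benzyloxy)phenyl]-1-hydroxyhept-4-en-3-one | O[C@H](c1ccc(OCc2ccccc2)cc1)CC(=O)/C=C/CCc1ccc(OCc2ccccc2)cc1 | intermediate
9 | 5-methoxybenzene-1,3-diol | COc1cc(O)cc(O)c1 | starting material
10 | 1-methoxy-3,5-bis(methoxymethoxy)benzene | COCOc1cc(OC)cc(OCOC)c1 | intermediate
11 | [4-methoxy-2,6-bis(methoxymethoxy)phenyl]lithium | [Li]c1c(OCOC)cc(OC)cc1OCOC | intermediate
12 | dichloro[4-methoxy-2,6-bis(methoxymethoxy)phenyl]cerium | Cl[Ce](Cl)c1c(OCOC)cc(OC)cc1OCOC | intermediate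
13 | (1S,4E)-1,7-bis[4-(benzyloxy)phenyl]-3-[4-methoxy-2,6-bis(methoxymethoxy)phenyl]hept-4-ene-1,3-diol (both C3 epimers) | O[C@H](c1ccc(OCc2ccccc2)cc1)CC(O)(c1c(OCOC)cc(OC)cc1OCOC)/C=C/CCc1ccc(OCc2ccccc2)cc1 | intermediate
14 | (2S,6S)-2-[4-(benzyloxy)phenyl]-6-{2-[4-(benzyloxy)phenyl]ethyl}-4-[4-methoxy-2,6-bis(methoxymethoxy)phenyl]-3,6-dihydro-2H-pyran | COCOc1cc(OC)cc(OCOC)c1C1=C[C@H](CCc2ccc(OCc3ccccc3)cc2)O[C@H](c2ccc(OCc3ccccc3)cc2)C1 | intermediate
15 | 4-[(2S,4R,6S)-6-[2-(4-hydroxyphenyl)ethyl]-4-[4-methoxy-2,6-bis(methoxymethoxy)phenyl]oxan-2-yl]phenol | COCOc1cc(OC)cc(OCOC)c1[C@@H]1C[C@H](CCc2ccc(O)cc2)O[C@H](c2ccc(O)cc2)C1 | intermediate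
16 | N-methoxy-N-methylacetamide | CC(=O)N(C)OC | starting material
17 | trilithiated 15 (dilithium bis-phenoxide, ring A lithiated between OMOM and OMe) | COCOc1cc(OC)c([Li])c(OCOC)c1[C@@H]1C[C@H](CCc2ccc([O-])cc2)O[C@H](c2ccc([O-])cc2)C1.[Li+].[Li+] | intermediate
18 | 1-{3-[(2S,4R,6S)-2-(4-hydroxyphenyl)-6-[2-(4-hydroxyphenyl)ethyl]oxan-4-yl]-6-methoxy-2,4-bis(methoxymethoxy)phenyl}ethan-1-one | COCOc1cc(OC)c(C(C)=O)c(OCOC)c1[C@@H]1C[C@H](CCc2ccc(O)cc2)O[C@H](c2ccc(O)cc2)C1 | intermediate
19 | 4-(methoxymethoxy)benzaldehyde | COCOc1ccc(C=O)cc1 | starting material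
20 | (2E)-1-{3-[(2S,4R,6S)-2-(4-hydroxyphenyl)-6-[2-(4-hydroxyphenyl)ethyl]oxan-4-yl]-6-methoxy-2,4-bis(methoxymethoxy)phenyl}-3-[4-(methoxymethoxy)phenyl]prop-2-en-1-one | COCOc1cc(OC)c(C(=O)/C=C/c2ccc(OCOC)cc2)c(OCOC)c1[C@@H]1C[C@H](CCc2ccc(O)cc2)O[C@H](c2ccc(O)cc2)C1 | intermediate
21 | (2E)-1-{2,4-dihydroxy-3-[(2S,4R,6S)-2-(4-hydroxyphenyl)-6-[2-(4-hydroxyphenyl)ethyl]oxan-4-yl]-6-methoxyphenyl}-3-(4-hydroxyphenyl)prop-2-en-1-one | COc1cc(O)c([C@@H]2C[C@H](CCc3ccc(O)cc3)O[C@H](c3ccc(O)cc3)C2)c(O)c1C(=O)/C=C/c1ccc(O)cc1 | target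

**Total steps:** 11. **Longest linear sequence:** 10 steps (1 → 3 → 5 → 6 → 8 → 13 → 14 → 15 → 18 → 20 → 21); step 5 is the only side branch.

**Steps most likely to fail**

Step 6. The metal aldolate of 8 may fragment by retro-aldol cleavage, or the ketone may be enolised in place of 1,2-addition. The fallback sets out from 8 and closes the ring before ring A is brought in. Amberlyst-15 in CH2Cl2 should equilibrate 8 by reversible oxa-Michael addition to the cis ketone (2S,6S)-2-[4-(benzyloxy)phenyl]-6-{2-[4-(benzyloxy)phenyl]ethyl}oxan-4-one F1. Addition of arylcerium 12 to this ketone, which has no free hydroxyl, should give the tertiary carbinol (2S,6S)-2-[4-(benzyloxy)phenyl]-6-{2-[4-(benzyloxy)phenyl]ethyl}-4-[4-methoxy-2,6-bis(methoxymethoxy)phenyl]oxan-4-ol F2. PPTS then dehydrates it to 14 together with its double-bond isomer (2S,6S)-6-[4-(benzyloxy)phenyl]-2-{2-[4-(benzyloxy)phenyl]ethyl}-4-[4-methoxy-2,6-bis(methoxymethoxy)phenyl]-3,6-dihydro-2H-pyran F3. Both alkenes are hydrogenated under the conditions of step 8, so the detour comes back to the route at 15. It still forms the O1–C6 bond in the ring-closing event and also bypasses step 7, should the cis selectivity there prove insufficient.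

Step 8. Facial selectivity may be poor on a hindered trisubstituted alkene, or the allylic C6–O bond may be hydrogenolysed. The fallback sets out from 14 and uses radical hydrogen-atom-transfer hydrogenation (Mn(dpm)3, PhSiH3, t-BuOOH, i-PrOH, rt). It should reduce the alkene through a C4 benzylic radical that is quenched from the axial direction, giving the thermodynamically preferred all-equatorial (2S,4R,6S)-2-[4-(benzyloxy)phenyl]-6-{2-[4-(benzyloxy)phenyl]ethyl}-4-[4-methoxy-2,6-bis(methoxymethoxy)phenyl]oxane F4 without touching C–O bonds. Hydrogenolysis of its two benzyl ethers (H2, Pd/C, EtOAc) then comes back to the route at 15.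

Step 9. Lithiation of a sparingly soluble trianion may be incomplete or may compete at other sites. The fallback sets out from 15 and replaces C–H lithiation by electrophilic halogenation and halogen–metal exchange. NBS (1 equiv, CH2Cl2, −78 °C) should attack only the trioxygenated ring A and give the aryl bromide 4-[(2S,4R,6S)-4-[3-bromo-4-methoxy-2,6-bis(methoxymethoxy)phenyl]-6-[2-(4-hydroxyphenyl)ethyl]oxan-2-yl]phenol F5. Deprotonation of the phenols with MeLi, bromine–lithium exchange with t-BuLi at −78 °C (which regenerates 17) and trapping with 16 then come back to the route at 18.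

**Further compounds**
F1 | step 6 | (2S,6S)-2-[4-(benzyloxy)phenyl]-6-{2-[4-(benzyloxy)phenyl]ethyl}oxan-4-one | O=C1C[C@H](CCc2ccc(OCc3ccccc3)cc2)O[C@H](c2ccc(OCc3ccccc3)cc2)C1
F2 | step 6 | (2S,6S)-2-[4-(benzyloxy)phenyl]-6-{2-[4-(benzyloxy)phenyl]ethyl}-4-[4-methoxy-2,6-bis(methoxymethoxy)phenyl]oxan-4-ol (both C4 epimers) | COCOc1cc(OC)cc(OCOC)c1C1(O)C[C@H](CCc2ccc(OCc3ccccc3)cc2)O[C@H](c2ccc(OCc3ccccc3)cc2)C1
F3 | step 6 | (2S,6S)-6-[4-(benzyloxy)phenyl]-2-{2-[4-(benzyloxy)phenyl]ethyl}-4-[4-methoxy-2,6-bis(methoxymethoxy)phenyl]-3,6-dihydro-2H-pyran | COCOc1cc(OC)cc(OCOC)c1C1=C[C@@H](c2ccc(OCc3ccccc3)cc2)O[C@@H](CCc2ccc(OCc3ccccc3)cc2)C1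
F4 | step 8 | (2S,4R,6S)-2-[4-(benzyloxy)phenyl]-6-{2-[4-(benzyloxy)phenyl]ethyl}-4-[4-methoxy-2,6-bis(methoxymethoxy)phenyl]oxane | COCOc1cc(OC)cc(OCOC)c1[C@@H]1C[C@H](CCc2ccc(OCc3ccccc3)cc2)O[C@H](c2ccc(OCc3ccccc3)cc2)C1
F5 | step 9 | 4-[(2S,4R,6S)-4-[3-bromo-4-methoxy-2,6-bis(methoxymethoxy)phenyl]-6-[2-(4-hydroxyphenyl)ethyl]oxan-2-yl]phenol | COCOc1cc(OC)c(Br)c(OCOC)c1[C@@H]1C[C@H](CCc2ccc(O)cc2)O[C@H](c2ccc(O)cc2)C1
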